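Z, formed from X and the species Q, headed the agenda of a short meeting about a new flask, with D, X and L charged as listed below. The steps on the table were D ⇌ Q, X + Q ⇌ Z, L + Q → G and D + Z → E.

| flask | D | X | L | remark | time |
|---|---|---|---|---|---|
| cedar | 0.70 M | 0.45 M | 1.25 M | run made earlier |  |
| ash | 1.1 M | 0.45 M | 1.25 M | run made earlier |  |
| oak | 0.50 M | 0.23 M | 1.25 M | run made earlier |  |
| flask | 0.50 M | 0.450 M | 1.25 M |  | 15 d |

| run | time / d | Z / % | G / % | D / % |
|---|---|---|---|---|
| cedar | 2.08 | 1.3 | 6.5 | 74.7 |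
| cedar | 4.00 | 3.6 | 13.8 | 65.7 |
| cedar | 6.00 | 0 | 19.4 | 56.9 |
| cedar | 8.00 | 1.4 | 25.0 | 51.7 |
| cedar | 10.0 | 2.3 | 28.2 | 44.9 |
| cedar | 12.0 | 0 | 31.2 | 41.3 |
| ash | 2.08 | 1.3 | 5.4 | 74.0 |
| ash | 4.00 | 3.4 | 15.1 | 61.1 |
| ash | 6.00 | 2.0 | 17.6 | 54.2 |
| ash | 8.00 | 1.4 | 22.5 | 46.0 |
| ash | 10.0 | 0 | 25.5 | 42.1 |
| ash | 12.0 | 3.6 | 28.9 | 35.9 |
| oak | 1.04 | 0.6 | 4.6 | 83.9 |
| oak | 3.00 | 3.0 | 10.8 | 75.5 |
| oak | 6.00 | 0 | 19.7 | 65.9 |
| oak | 8.00 | 1.8 | 27.1 | 55.9 |
| oak | 12.0 | 1.9 | 35.4 | 47.5 |

(readings scatter by 1 percentage point)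

- in percentages every species weighs as the D in it: one E counts as two
- what was read earlier has a scatter of 1 percentage point, one standard deviation
- reactions considered so far: D <-> Q; X + Q <-> Z; L + Q -> G; D + Z -> E

1. ratio of Z to G at 8.0 h
2. ratio of Z to G at 50 h
3. ratio of Z to G at 15 d
4. which of Z and G there is more of at 15 d

The analyst reported that single Z readings lie too near their scatter to be used. The kineticist answered that a sum can be used: if both reversible steps stay near balance (a pre-equilibrium), Z follows D and X, and the ratio between them can be frozen. She summed Z and D over cedar and ash, both charged with 0.45 M of X, and obtained h = 0.0696 /M, the Z present divided by the D present and by the molarity of X charged. The analyst objected that oak reads Z over D as 0.0222, higher than the 0.0160 that h gives, but he accepted the gap as scatter of so few readings.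

The new flask has 0.450 M of X, so its Z over D should be 0.0313. The meeting then reckoned Z over G from that figure. At 50 h, the mean D and G of the first readings of cedar and ash, taken at 2.08 d, give 0.391. At 15 d, oak, which has the same D charge, extended along its last stretch gives D 40.3% and G 43.2%, so the ratio is 0.0292 and G leads. At 8.0 h, taking D as still whole and G as a straight line from oak's first reading gives roughly 2.12.

The forecast, which held that “Z behaves as a small, quasi-steady intermediate”, gave 0.35, 0.2, 0.045 and G in the lead.

The flask gives 3.26, 0.360 and 0.0321, with G ahead at 38.1% against 1.22% of Z.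

    D ⇌ Q (K = 0.128, k = 0.0291 /h)
    X + Q ⇌ Z (K = 0.705 /M, k = 1.01 /M/h)
    L + Q → G (k = 0.0138 /M/h)
    D + Z → E (k = 0.0474 /M/h)

In this flask the backward turnover of X + Q to Z is 99% of the forward one, and at 15.0 d L + Q uses Q at 0.037 of the forward rate of X + Q. Z over D there stands at 0.0333, against 0.0313 from h. In the neighbour with 1.1 M of X, h gives Z over D of 0.0766, so its 27.2% of D at 15 d should carry 2.08% of Z. That neighbour holds 2.30%, and its Z over G is 0.0720.

The runs were generated by integration for an exercise, noise included.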